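**Retrosynthetic overview**
1. Labdane numbering: ring A = C1–C5 and C10, ring B = C5–C10; C18/C19 on C4, C20 on C10, C17 = carboxyl carbon on C8, C11–C16 = dienyl chain on C9.
2. Feature used: ring B is a cyclohexene whose C6 oxygen and C7=C8 alkene are the trace of a 2-silyloxy diene C5=C6(OSi)–C7=C8 that has added to a C9=C10 enal (C11 = CHO, C20 on C10); the chain C1–C4 ties C5 to C10.
3. Key disconnection: C5–C10 and C8–C9 in one catalytic asymmetric intramolecular Diels–Alder reaction of an (E,Z,E)-siloxy trienal; rings A and B close together and C5, C9 and C10 are set.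
4. Trienal: C9=C10 by alkyne methylalumination, C3–C4 by conjugate addition to mesityl oxide, C7=C8 by aldol condensation, C5=C6 by kinetic enol silylation, enal by pivalate removal and MnO2.
5. After the cycloaddition: C11→C12 homologation, Saegusa oxidation to the 6-oxo-Δ7 enone, two Wittig reactions for the diene, Luche reduction and acetylation at C6, then C17 desilylation and oxidation to the acid.

Key step: step 9

Remark on configuration: the target as drawn is (5R,6S,9S,10S), an ent-labdane with C20, the C9 chain and the C6 acetoxy group on one face and H5 and H9 on the other. C17 is carried as a TBDPS ether, which tolerates the cationic Lewis acid of step 9 and is removed at the end without an oxidant in the presence of the diene. C8 is a stereocentre only between steps 9 and 11.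

Assumption: the (S)-configured oxazaborolidinium salt is assigned from the formyl C–H···O binding model, which should leave the Re face of C9 open. If correlation of the cycloadduct shows the opposite sense, the (R)-catalyst takes its place with no other change.

**Route**

Step 1
Reactants: 1 5-chloropent-1-yne
Product: 4 (E)-6-chloro-3-methylhex-2-en-1-ol, via alkenyldimethylalane 2 (not isolated), via lithium alkenylaluminate 3 (not isolated)
Conditions: Me3Al, Cp2ZrCl2 (25 mol %), CH2Cl2, 0 → 23 °C; evaporate; n-BuLi, THF, −78 °C; (CH2O)n, −78 → 23 °C; 1 M HCl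
Reagents that add atoms: trimethylaluminium C[Al](C)C; paraformaldehyde (as formaldehyde) C=O
Why: Zirconium-catalysed methylalumination of a terminal alkyne (Negishi carboalumination) is a syn addition with aluminium on the terminal carbon, and the derived aluminate attacks formaldehyde with retention, so the (E)-trisubstituted allylic alcohol (later C11–C9=C10 with C20) should form with defined geometry.

Step 2
Reactants: 4 (E)-6-chloro-3-methylhex-2-en-1-ol, 5 mesityl oxide
Product: 8 (E)-10-hydroxy-4,4,8-trimethyldec-8-en-2-one, via chloromagnesium alkoxide 6 (not isolated), via alkoxide Grignard reagent 7 (not isolated)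
Conditions: i-PrMgCl (1.0 equiv), THF, −20 °C; Mg (activated), THF, 65 °C; CuBr·SMe2 (10 mol %), 5, THF, −40 → 0 °C; 1 M HCl
Reagents that add atoms: none
Why: The hydroxyl is masked as its magnesium alkoxide so that the primary chloride can be converted into a Grignard reagent, and copper catalysis should direct it to conjugate addition at the β,β-dimethyl carbon of the enone, which creates the quaternary C4 and the C3–C4 bond.

Step 3
Reactants: 8 (E)-10-hydroxy-4,4,8-trimethyldec-8-en-2-one
Product: 9 (E)-3,7,7-trimethyl-9-oxodec-2-en-1-yl pivalate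
Conditions: pivaloyl chloride, pyridine, 4-(dimethylamino)pyridine (cat.), CH2Cl2, 0 → 23 °C
Reagents that add atoms: pivaloyl chloride CC(C)(C)C(Cl)=O
Why: Acylation of the primary allylic alcohol gives an ester without α-hydrogen that should survive the amide bases of steps 4 and 6 and can be removed by hydride in step 7 without acid or fluoride.

Step 4
Reactants: 9 (E)-3,7,7-trimethyl-9-oxodec-2-en-1-yl pivalate, 10 2-[(tert-butyldiphenylsilyl)oxy]acetaldehyde
Product: 12 (E)-12-[(tert-butyldiphenylsilyl)oxy]-11-hydroxy-3,7,7-trimethyl-9-oxododec-2-en-1-yl pivalate (racemic at the carbinol carbon), via lithium methyl-side enolate 11 (not isolated)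
Conditions: LiN(i-Pr)2, THF, −78 °C; 10, −78 °C; AcOH
Reagents that add atoms: none
Why: Kinetic deprotonation of the methyl ketone takes place at the methyl group (C7) and not at the neopentyl C5 methylene, and the lithium enolate adds to the aldehyde (directed aldol addition) to form C7–C8; the carbinol centre is formed as a racemate and disappears in step 5.

Step 5
Reactants: 12 aldol adduct
Product: 14 (2E,10E)-12-[(tert-butyldiphenylsilyl)oxy]-3,7,7-trimethyl-9-oxododeca-2,10-dien-1-yl pivalate, via β-mesyloxy ketone 13 (not isolated)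
Conditions: MeSO2Cl, Et3N, CH2Cl2, 0 → 23 °C
Reagents that add atoms: none
Why: Mesylation of the β-hydroxy ketone followed by E1cB elimination completes the aldol condensation and should give the conjugated (E)-enone C7=C8.

Step 6
Reactants: 14 (2E,10E)-dienone pivalate
Product: 16 (2E,8Z,10E)-9-[(tert-butyldimethylsilyl)oxy]-12-[(tert-butyldiphenylsilyl)oxy]-3,7,7-trimethyldodeca-2,8,10-trien-1-yl pivalate, via lithium cross-conjugated dienolate 15 (not isolated)
Conditions: LiN(SiMe3)2, THF, −78 °C; t-BuMe2SiCl, DMPU, −78 → 0 °C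
Reagents that add atoms: tert-butyldimethylsilyl chloride CC(C)(C)[Si](C)(C)Cl
Why: Kinetic deprotonation of an enone by a lithium amide removes the α′-proton (C5) rather than the γ-proton (C17), and the tert-alkyl group on C5 avoids the C7 vinyl group, so O-silylation of the enolate should give the (Z)-2-silyloxy diene (C4 cis to oxygen).

Step 7
Reactants: 16 silyl dienol ether pivalate
Product: 17 (2E,8Z,10E)-9-[(tert-butyldimethylsilyl)oxy]-12-[(tert-butyldiphenylsilyl)oxy]-3,7,7-trimethyldodeca-2,8,10-trien-1-ol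
Conditions: i-Bu2AlH (2.5 equiv), CH2Cl2, −78 °C; aq. potassium sodium tartrate
Reagents that add atoms: none
Why: Hydride reduction cleaves the pivalate under aprotic, non-acidic conditions to which the silyl dienol ether and the TBDPS ether are inert (ester reduction).

Step 8
Reactants: 17 trienol
Product: 18 (2E,8Z,10E)-9-[(tert-butyldimethylsilyl)oxy]-12-[(tert-butyldiphenylsilyl)oxy]-3,7,7-trimethyldodeca-2,8,10-trienal
Conditions: MnO2, CH2Cl2, 23 °C
Reagents that add atoms: none
Why: Heterogeneous allylic oxidation with MnO2 is neutral, should keep the (E)-geometry of the trisubstituted alkene and should leave the silyl dienol ether untouched.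

Step 9
Reactants: 18 (E,Z,E)-siloxy trienal
Product: 19 (1R,2R,4aR,8aR)-4-[(tert-butyldimethylsilyl)oxy]-2-{[(tert-butyldiphenylsilyl)oxy]methyl}-5,5,8a-trimethyl-1,2,4a,5,6,7,8,8a-octahydronaphthalene-1-carbaldehyde (trans-fused; C9 formyl, C8 silyloxymethyl and C20 on one face)
Conditions: (S)-3,3-diphenyl-1-(2-methylphenyl)tetrahydro-1H,3H-pyrrolo[1,2-c][1,3,2]oxazaborole (20 mol %), HN(SO2CF3)2 (20 mol %), CH2Cl2 (0.02 M), −78 → −40 °C; Et3N
Reagents that add atoms: none
Why: The cationic boron binds the formyl oxygen of the s-trans (E)-enal, lowers its LUMO and lets the electron-rich 2-silyloxy diene add in a concerted, asynchronous [4+2] in which C5–C10 bonding runs ahead of C8–C9. The closest known reactions are the chiral oxazaborolidinium-catalysed Diels–Alder additions of 2-silyloxy dienes to enals and the Lewis-acid-catalysed intramolecular Diels–Alder reaction of undeca-2,8,10-trienals to trans-decalins. Ring B (C5–C10) closes as the cyclohexene of the [4+2] with the C6=C7 silyl enol ether as its new alkene, and ring A (C1–C5, C10) closes at the same time as the six-membered ring of the four-carbon tether, which lies exo to the diene in a chair-like arrangement. C9 and C10 are related by the (E)-enal (CHO cis to C20) and fixed in the absolute sense by the catalyst, whose aryl group should cover one enal face so that the diene bonds to the Re face of C9; C5 follows from the (Z)-enol ether with the tether exo (H5 trans to C20, trans fusion) and C8 from the (E)-C7=C8 alkene with the formyl group endo (C17 cis to CHO). The step needs endo over exo and one enal face: Lewis-acid coordination should strengthen the endo preference of the formyl group, the (E)-enal then forces the tether exo, and the (Z)-geometry at C5=C6 keeps the tert-alkyl terminus outside so that the s-cis diene is reachable.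

Step 10
Reactants: 19 cycloadduct aldehyde
Product: 20 methyl enol ether (19 with C9–CH=CH–OCH3 in place of the formyl group, E/Z mixture at C11=C12; ring stereocentres unchanged)
Conditions: MeOCH2PPh3Cl, KN(SiMe3)2, THF, 0 °C; 19, −78 → 23 °C
Reagents that add atoms: (methoxymethyl)triphenylphosphonium chloride COC[P+](c1ccccc1)(c1ccccc1)c1ccccc1.[Cl-]
Why: Wittig reaction with the methoxymethylene ylide adds C12 under basic, acid-free conditions that keep the silyl enol ether, and the equatorial C9 substituent has no drive to epimerise.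

Step 11
Reactants: 20 methyl enol ether
Product: 21 6-oxo-Δ7 enone (C6 ketone, C7=C8 with CH2OTBDPS on C8, C9 2-methoxyvinyl as E/Z mixture; H5 and H9 cis to each other and trans to C20)
Conditions: Pd(OAc)2 (1.2 equiv), MeCN, 23 → 40 °C
Reagents that add atoms: none
Why: Saegusa oxidation: the silyl enol ether should transfer to palladium as its enolate, and β-hydride elimination can only take H8, so the enone forms at C7=C8 and the C8 stereocentre is erased, while the alkyl enol ether has no silicon to transfer and should stay.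

Step 12
Reactants: 21 enone methyl enol ether
Product: 22 aldehyde enone (C9–CH2–CHO, C12 = CHO; ring as in 21)
Conditions: 2 M HCl, THF, 0 → 23 °C
Reagents that add atoms: water O
Why: Acid-catalysed hydrolysis of the alkyl enol ether releases the homologated aldehyde, and the TBDPS ether and the conjugated enone should be stable to dilute acid.

Step 13
Reactants: 22 aldehyde enone
Product: 23 enal enone (C9–CH2–CH=C(CH3)–CHO, 12E; ring as in 21)
Conditions: Ph3P=C(CH3)CHO, toluene, 90 °C
Reagents that add atoms: 2-(triphenylphosphoranylidene)propanal CC(C=O)=P(c1ccccc1)(c1ccccc1)c1ccccc1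
Why: Wittig reaction of a stabilised ylide should give the (E)-2-methyl enal and should react only with the aldehyde, since the hindered conjugated C6 ketone is inert to it.

Step 14
Reactants: 23 enal enone
Product: 24 dienyl enone (C9–CH2–CH=C(CH3)–CH=CH2, 12E; C6 ketone, C7=C8)
Conditions: Ph3PCH3Br, KN(SiMe3)2, THF, 0 °C; 23, −78 → 0 °C
Reagents that add atoms: methyltriphenylphosphonium bromide C[P+](c1ccccc1)(c1ccccc1)c1ccccc1.[Br-]
Why: Wittig methylenation should take place at the unhindered enal carbonyl at low temperature, faster than any reaction of the ylide with the hindered C6 carbonyl or its γ-hydrogens.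

Step 15
Reactants: 24 dienyl enone
Product: 25 (6S)-allylic alcohol (C6–OH axial and cis to C20; otherwise as 24)
Conditions: NaBH4, CeCl3·7H2O, MeOH/THF, −78 → −20 °C
Reagents that add atoms: none
Why: Luche 1,2-reduction: hydride should approach the carbonyl from the face opposite to the two syn-axial methyl groups (C20 on C10 and the axial methyl on C4), which places the hydroxyl on the face of C20.

Step 16
Reactants: 25 allylic alcohol
Product: 26 (6S)-acetate (C6–OAc cis to C20; C17 TBDPS ether)
Conditions: Ac2O, 4-(dimethylamino)pyridine, pyridine, 50 °C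
Reagents that add atoms: acetic anhydride CC(=O)OC(C)=O
Why: Nucleophilic acyl-transfer catalysis acetylates the hindered axial alcohol at oxygen with retention at C6.

Step 17
Reactants: 26 acetate silyl ether
Product: 27 17-alcohol (C8–CH2OH; 6-acetate and diene intact)
Conditions: HF·pyridine, pyridine, THF, 0 → 23 °C
Reagents that add atoms: none
Why: Buffered fluoride cleaves the primary TBDPS ether, and the acetate cannot migrate because C17 and C6 are trans across C7=C8.

Step 18
Reactants: 27 17-alcohol
Product: 28 17-aldehyde (C8–CHO conjugated with C7=C8)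
Conditions: MnO2, CH2Cl2, 23 °C
Reagents that add atoms: none
Why: Allylic oxidation with MnO2 is selective for the allylic primary alcohol and neutral toward the acetate and the diene.

Step 19
Reactants: 28 17-aldehyde
Product: 29 (5R,6S,9S,10S,12E)-6-acetoxylabda-7,12,14-trien-17-oic acid (target)
Conditions: NaClO2, NaH2PO4, 2-methylbut-2-ene, t-BuOH/H2O, 0 → 23 °C
Reagents that add atoms: sodium chlorite [Na+].[O-]Cl=O
Why: Pinnick oxidation converts the enal into the acid without touching alkenes or the acetate, and the alkene scavenger removes the hypochlorous acid that would otherwise attack the diene.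

**Compound list**
1 | 5-chloropent-1-yne | C#CCCCCl | starting material
2 | (E)-(5-chloro-2-methylpent-1-en-1-yl)dimethylalane | C[Al](C)/C=C(\C)CCCCl | intermediate (not isolated)
3 | lithium butyl[(E)-5-chloro-2-methylpent-1-en-1-yl]dimethylaluminate | [Li+].CCCC[Al-](C)(C)/C=C(\C)CCCCl | intermediate (not isolated)
4 | (E)-6-chloro-3-methylhex-2-en-1-ol | OC/C=C(\C)CCCCl | intermediate
5 | mesityl oxide (4-methylpent-3-en-2-one) | CC(=O)C=C(C)C | starting material
6 | chloromagnesium (E)-6-chloro-3-methylhex-2-en-1-olate | Cl[Mg]OC/C=C(\C)CCCCl | intermediate (not isolated)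
7 | chloromagnesium (E)-6-(chloromagnesio)-3-methylhex-2-en-1-olate | Cl[Mg]OC/C=C(\C)CCC[Mg]Cl | intermediate (not isolated)
8 | (E)-10-hydroxy-4,4,8-trimethyldec-8-en-2-one | CC(=O)CC(C)(C)CCC/C(C)=C/CO | intermediate
9 | (E)-3,7,7-trimethyl-9-oxodec-2-en-1-yl pivalate | CC(=O)CC(C)(C)CCC/C(C)=C/COC(=O)C(C)(C)C | intermediate
10 | 2-[(tert-butyldiphenylsilyl)oxy]acetaldehyde | O=CCO[Si](c1ccccc1)(c1ccccc1)C(C)(C)C | starting material
11 | lithium enolate of 9 on the methyl side (C6–OLi, C6=C7) | [Li]OC(=C)CC(C)(C)CCC/C(C)=C/COC(=O)C(C)(C)C | intermediate (not isolated)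
12 | (E)-12-[(tert-butyldiphenylsilyl)oxy]-11-hydroxy-3,7,7-trimethyl-9-oxododec-2-en-1-yl pivalate, racemic at the carbinol carbon | CC(C)(C)C(=O)OC/C=C(\C)CCCC(C)(C)CC(=O)CC(O)CO[Si](c1ccccc1)(c1ccccc1)C(C)(C)C | intermediate
13 | 11-methanesulfonate of 12 | CC(C)(C)C(=O)OC/C=C(\C)CCCC(C)(C)CC(=O)CC(OS(C)(=O)=O)CO[Si](c1ccccc1)(c1ccccc1)C(C)(C)C | intermediate (not isolated)
14 | (2E,10E)-12-[(tert-butyldiphenylsilyl)oxy]-3,7,7-trimethyl-9-oxododeca-2,10-dien-1-yl pivalate | CC(C)(C)C(=O)OC/C=C(\C)CCCC(C)(C)CC(=O)/C=C/CO[Si](c1ccccc1)(c1ccccc1)C(C)(C)C | intermediate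
15 | lithium (Z)-dienolate of 14 (C5=C6–OLi) | CC(C)(C)C(=O)OC/C=C(\C)CCCC(C)(C)/C=C(O[Li])/C=C/CO[Si](c1ccccc1)(c1ccccc1)C(C)(C)C | intermediate (not isolated)
16 | (2E,8Z,10E)-9-[(tert-butyldimethylsilyl)oxy]-12-[(tert-butyldiphenylsilyl)oxy]-3,7,7-trimethyldodeca-2,8,10-trien-1-yl pivalate | CC(C)(C)C(=O)OC/C=C(\C)CCCC(C)(C)/C=C(O[Si](C)(C)C(C)(C)C)/C=C/CO[Si](c1ccccc1)(c1ccccc1)C(C)(C)C | intermediate
17 | (2E,8Z,10E)-9-[(tert-butyldimethylsilyl)oxy]-12-[(tert-butyldiphenylsilyl)oxy]-3,7,7-trimethyldodeca-2,8,10-trien-1-ol | OC/C=C(\C)CCCC(C)(C)/C=C(O[Si](C)(C)C(C)(C)C)/C=C/CO[Si](c1ccccc1)(c1ccccc1)C(C)(C)C | intermediate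
18 | (2E,8Z,10E)-9-[(tert-butyldimethylsilyl)oxy]-12-[(tert-butyldiphenylsilyl)oxy]-3,7,7-trimethyldodeca-2,8,10-trienal (key-step precursor) | O=C/C=C(\C)CCCC(C)(C)/C=C(O[Si](C)(C)C(C)(C)C)/C=C/CO[Si](c1ccccc1)(c1ccccc1)C(C)(C)C | intermediate
19 | (1R,2R,4aR,8aR)-4-[(tert-butyldimethylsilyl)oxy]-2-{[(tert-butyldiphenylsilyl)oxy]methyl}-5,5,8a-trimethyl-1,2,4a,5,6,7,8,8a-octahydronaphthalene-1-carbaldehyde (key-step product) | O=C[C@@H]1[C@H](CO[Si](c3ccccc3)(c3ccccc3)C(C)(C)C)C=C(O[Si](C)(C)C(C)(C)C)[C@@H]2C(C)(C)CCC[C@@]12C | intermediate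
20 | methyl enol ether of 19 (C9–CH=CH–OCH3, E/Z mixture; ring stereocentres as in 19) | COC=C[C@@H]1[C@H](CO[Si](c3ccccc3)(c3ccccc3)C(C)(C)C)C=C(O[Si](C)(C)C(C)(C)C)[C@@H]2C(C)(C)CCC[C@@]12C | intermediate
21 | 6-oxo-Δ7 enone with C9 2-methoxyvinyl (E/Z mixture) and C8 CH2OTBDPS; H5 and H9 cis, both trans to C20 | COC=C[C@@H]1C(CO[Si](c3ccccc3)(c3ccccc3)C(C)(C)C)=CC(=O)[C@@H]2C(C)(C)CCC[C@@]12C | intermediate
22 | 6-oxo-Δ7 enone with C9 CH2CHO (C12 aldehyde) | O=CC[C@@H]1C(CO[Si](c3ccccc3)(c3ccccc3)C(C)(C)C)=CC(=O)[C@@H]2C(C)(C)CCC[C@@]12C | intermediate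
23 | 6-oxo-Δ7 enone with C9 (E)-CH2CH=C(CH3)CHO | O=C/C(C)=C/C[C@@H]1C(CO[Si](c3ccccc3)(c3ccccc3)C(C)(C)C)=CC(=O)[C@@H]2C(C)(C)CCC[C@@]12C | intermediate
24 | 6-oxo-Δ7 enone with C9 (E)-CH2CH=C(CH3)CH=CH2 (17-TBDPS-oxy-labda-7,12E,14-trien-6-one) | C=C/C(C)=C/C[C@@H]1C(CO[Si](c3ccccc3)(c3ccccc3)C(C)(C)C)=CC(=O)[C@@H]2C(C)(C)CCC[C@@]12C | intermediate
25 | (6S)-17-TBDPS-oxy-labda-7,12E,14-trien-6-ol (OH cis to C20) | C=C/C(C)=C/C[C@@H]1C(CO[Si](c3ccccc3)(c3ccccc3)C(C)(C)C)=C[C@H](O)[C@@H]2C(C)(C)CCC[C@@]12C | intermediate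
26 | (6S)-6-acetoxy-17-TBDPS-oxy-labda-7,12E,14-triene | C=C/C(C)=C/C[C@@H]1C(CO[Si](c3ccccc3)(c3ccccc3)C(C)(C)C)=C[C@H](OC(C)=O)[C@@H]2C(C)(C)CCC[C@@]12C | intermediate
27 | (6S)-6-acetoxylabda-7,12E,14-trien-17-ol | C=C/C(C)=C/C[C@@H]1C(CO)=C[C@H](OC(C)=O)[C@@H]2C(C)(C)CCC[C@@]12C | intermediate
28 | (6S)-6-acetoxylabda-7,12E,14-trien-17-al | C=C/C(C)=C/C[C@@H]1C(C=O)=C[C@H](OC(C)=O)[C@@H]2C(C)(C)CCC[C@@]12C | intermediate
29 | (5R,6S,9S,10S,12E)-6-acetoxylabda-7,12,14-trien-17-oic acid | C=C/C(C)=C/C[C@@H]1C(C(=O)O)=C[C@H](OC(C)=O)[C@@H]2C(C)(C)CCC[C@@]12C | target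

**Totals and risks**

Total step count: 19. Longest linear sequence: 19 steps (1 → 29); compounds 5 and 10 are bought.

Most likely to fail:

Step 9. The β,β-disubstituted enal may react slowly under the bulky cationic catalyst, so that protodesilylation or intermolecular Mukaiyama-type addition of the silyl dienol ether competes, and endo or facial selectivity may be insufficient. The fallback sets out from 18 and gives up catalyst control for resolution. Me2AlCl in CH2Cl2 at −78 °C should give the trans-fused adduct as a racemate, that is 19 together with the mirror-image aldehyde F1. Reduction with i-Bu2AlH gives the primary alcohol F2 and its enantiomer F3. Esterification with (S)-2-methoxy-2-phenylacetic acid (DCC, 4-(dimethylamino)pyridine) gives the mandelate F4 from F2 and the diastereomeric mandelate F5 from F3, which are separated by chromatography. i-Bu2AlH cleaves F4 back to F2, and Parikh–Doering oxidation (SO3·pyridine, DMSO, i-Pr2NEt) returns to the route at 19.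

Step 11. Palladium may engage the alkyl enol ether or the transfer of the TBS enol ether to palladium may stall, leaving a mixture. The fallback sets out from 20 and no longer depends on the silyl enol ether. Aqueous HCl in THF hydrolyses both enol ethers to the keto aldehyde F6. The stabilised ylide Ph3P=C(CH3)CHO gives the keto enal F7, and methylenation with Ph3P=CH2 gives the keto diene F8, since the saturated, hindered C6 ketone stays out of both Wittig reactions. LiN(i-Pr)2 at −78 °C forms the C7 lithium enolate F9, PhSeBr gives the 7-phenylselanyl ketone F10 (selenium axial, cis to H8), and H2O2/pyridine brings about selenoxide syn-elimination. Dehydrogenation of this ketone is possible only toward C8, because C4 and C10 carry no hydrogen. The sequence returns to the route at 24.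

Step 2. Magnesium insertion into the aggregated chloro alkoxide may be incomplete, or the alkoxide-bearing Grignard reagent may add 1,2 to the hindered enone. The fallback sets out from 4 and uses a protected, ordinary Grignard reagent with silyl activation of the enone. TBSCl/imidazole gives the silyl ether F11, and magnesium in THF gives the Grignard reagent F12. CuBr·SMe2-catalysed addition to 5 in the presence of Me3SiCl gives the trimethylsilyl enol ether F13, which dilute acid on work-up converts into the ketone F14. Pyridinium p-toluenesulfonate in methanol removes the TBS group and returns to the route at 8.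

Further compounds
F1 | step 9 | mirror image of 19 (formed with 19 as the racemate) | O=C[C@H]1[C@@H](CO[Si](c3ccccc3)(c3ccccc3)C(C)(C)C)C=C(O[Si](C)(C)C(C)(C)C)[C@H]2C(C)(C)CCC[C@]12C
F2 | step 9 | primary alcohol from 19 (C9–CH2OH) | OC[C@@H]1[C@H](CO[Si](c3ccccc3)(c3ccccc3)C(C)(C)C)C=C(O[Si](C)(C)C(C)(C)C)[C@@H]2C(C)(C)CCC[C@@]12C
F3 | step 9 | enantiomer of F2 | OC[C@H]1[C@@H](CO[Si](c3ccccc3)(c3ccccc3)C(C)(C)C)C=C(O[Si](C)(C)C(C)(C)C)[C@H]2C(C)(C)CCC[C@]12C
F4 | step 9 | (S)-2-methoxy-2-phenylacetate of F2 | CO[C@H](C(=O)OC[C@@H]1[C@H](CO[Si](c3ccccc3)(c3ccccc3)C(C)(C)C)C=C(O[Si](C)(C)C(C)(C)C)[C@@H]2C(C)(C)CCC[C@@]12C)c4ccccc4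
F5 | step 9 | (S)-2-methoxy-2-phenylacetate of F3 | CO[C@H](C(=O)OC[C@H]1[C@@H](CO[Si](c3ccccc3)(c3ccccc3)C(C)(C)C)C=C(O[Si](C)(C)C(C)(C)C)[C@H]2C(C)(C)CCC[C@]12C)c4ccccc4
F6 | step 11 | keto aldehyde (C6 ketone, C7 methylene, C9–CH2CHO, C8 CH2OTBDPS) | O=CC[C@@H]1[C@H](CO[Si](c3ccccc3)(c3ccccc3)C(C)(C)C)CC(=O)[C@@H]2C(C)(C)CCC[C@@]12C
F7 | step 11 | keto enal (C9 (E)-CH2CH=C(CH3)CHO) | O=C/C(C)=C/C[C@@H]1[C@H](CO[Si](c3ccccc3)(c3ccccc3)C(C)(C)C)CC(=O)[C@@H]2C(C)(C)CCC[C@@]12C
F8 | step 11 | keto diene (C9 (E)-CH2CH=C(CH3)CH=CH2) | C=C/C(C)=C/C[C@@H]1[C@H](CO[Si](c3ccccc3)(c3ccccc3)C(C)(C)C)CC(=O)[C@@H]2C(C)(C)CCC[C@@]12C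
F9 | step 11 | C7 lithium enolate of F8 (C6–OLi, C6=C7) | C=C/C(C)=C/C[C@@H]1[C@H](CO[Si](c3ccccc3)(c3ccccc3)C(C)(C)C)C=C(O[Li])[C@@H]2C(C)(C)CCC[C@@]12C
F10 | step 11 | 7-phenylselanyl ketone (Se cis to H8) | C=C/C(C)=C/C[C@@H]1[C@H](CO[Si](c3ccccc3)(c3ccccc3)C(C)(C)C)[C@@H]([Se]c4ccccc4)C(=O)[C@@H]2C(C)(C)CCC[C@@]12C
F11 | step 2 | tert-butyl{[(E)-6-chloro-3-methylhex-2-en-1-yl]oxy}dimethylsilane | CC(C)(C)[Si](C)(C)OC/C=C(\C)CCCCl
F12 | step 2 | Grignard reagent of F11 | CC(C)(C)[Si](C)(C)OC/C=C(\C)CCC[Mg]Cl
F13 | step 2 | trimethylsilyl enol ether of F14 (C5=C6–OSiMe3) | C[Si](C)(C)OC(C)=CC(C)(C)CCC/C(C)=C/CO[Si](C)(C)C(C)(C)C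
F14 | step 2 | (E)-10-[(tert-butyldimethylsilyl)oxy]-4,4,8-trimethyldec-8-en-2-one | CC(=O)CC(C)(C)CCC/C(C)=C/CO[Si](C)(C)C(C)(C)C
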